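Time is the first setting to turn on these flasks, in which E meets L to give X and meets G to give J.

| flask | E | L | G | remark | time |
|---|---|---|---|---|---|
| east | 0.12 M | 2.5 equiv | 0.20 equiv | run made earlier |  |
| south-east | 0.84 M | 2.5 equiv | 0.20 equiv | run made earlier |  |
| teal | 0.20 M | 2.50 equiv | 0.200 equiv |  | 8.0 min |
| violet | 0.30 M | 2.50 equiv | 0.200 equiv |  | 8.0 min |
| blue | 0.50 M | 2.50 equiv | 0.200 equiv |  | 8.0 min |
| amber | 0.60 M | 2.50 equiv | 0.200 equiv |  | 8.0 min |
| ochre | 1.0 M | 2.50 equiv | 0.200 equiv |  | 8.0 min |

| run | time / min | X / % | J / % | E / % |
|---|---|---|---|---|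
| east | 0.333 | 20 | 5 | 73 |
| east | 1.00 | 48 | 6 | 47 |
| east | 2.00 | 64 | 5 | 27 |
| east | 3.00 | 77 | 6 | 17 |
| east | 4.00 | 81 | 5 | 12 |
| south-east | 0.833 | 91 | 9 | 3 |
| south-east | 1.50 | 92 | 8 | 0 |
| south-east | 2.50 | 94 | 6 | 0 |
| south-east | 3.00 | 95 | 7 | 0 |
| south-east | 4.00 | 93 | 8 | 0 |

(scatter of a reading: 1.5 percentage points)

- "hardly changes" means that all values lie within two and a half points (for a concentration: within two and a half percent of the largest)

* share of X in all that became X or J for teal, violet, blue, amber, ochre, in this order
* the course of these numbers from the first flask to the last (falls all the way / rises all the way / hardly changes / rises, then falls / falls, then rises)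

In the east run E has lost half of its charge by 1.00 min. If that time shrinks in proportion to concentration, as expected for partners charged in constant equivalents, teal's is 0.600 min, so 8.0 min is 13.3 such times. J reads 5 % at 0.333 min and 5 % at 4.00 min, so X grows against a flat J while E lasts, and the row asks for the share of X, the selectivity, at the end of E.

Concentration is the other setting. The mean J is 5.40 % of the E charged in the east run and 7.60 % in the south-east run. G, charged at 0.200 equiv, is the limiting reagent of the step to J. Dividing by that charge gives 27.0 % and 38.0 %, and together 32.5 %, for the capture fraction f, the part of the G charged that ends as J. Once E has become X or J, the share of X is one minus f times the equivalents of G.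

The reckoning made here holds f level, on the assumption that G is contested by two steps that each have two partners, which speed up alike when equivalents stay constant. That puts each flask near 93.5 %. To leave the margin of 2.5 points, f must spread along the row by 12.5 % of the G charge, and the two runs differ by less, at 11 percentage points.

The forecast instead lets the share drift: 93.8 %, 93.2 %, 92.7 %, 92.6 %, 92.3 %, so hardly changes, with the ground “Since G is a fixed 0.20 equiv, J stays a nearly constant percentage”.

The flasks give 93.1 %, 93.1 %, 93.1 %, 93.1 %, 93.1 %: hardly changes.

    E + L → X (k = 0.0450 L mol⁻¹ s⁻¹)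
    E + G → J (k = 0.290 L mol⁻¹ s⁻¹)
    L → Z (k = 8.90 × 10⁻⁴ s⁻¹)
    G + L → D (k = 0.200 L mol⁻¹ s⁻¹)

In violet, G fell under a fiftieth of its charge by 0.345 min. In teal, E + G to J and G + L to D ran while G was there, with half of the turnover to D done by 0.0797 min; E + L to X ran on with 59 % of its turnover behind it at 0.800 min, and 36 % of the L charged stood at 8.00 min, after E + L to X, G + L to D and L to Z had all drawn on it. The shape would fail with f spread by 12.5 %, but beside the 32.5 % read earlier, f stands at 34.5 % in teal and 34.3 % in ochre. In ochre, G stands at 0 % and D at 0.131 M at 8.00 min.

The runs were computed with made-up constants; scatter was added.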